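**Plan**

1. Numbering: oxepane O1, C2 (quaternary), C3 (carbinol), C4–C7; exocyclic C1'–C2'; side chain C1''–C8'' counted outward from C2.
2. Retrosynthetic cuts, in order: C5''–C6'' (Weinreb amide + alkenyllithium), C2''–C3'' (alkyl–alkyl Negishi), the ring bond C2–C3, then the enol ether carbon on O1 (acrylate methylenation) and C5–C6 (B-alkyl Suzuki).
3. Enabling feature: C2 carries O1, a methyl group and a chain whose first two carbons can be a vinyl group, and it is bonded to the C3 carbinol. The C2–C3 bond of the oxepane is therefore what a γ-alkoxy-γ-methylallyl boronate, tethered through O1–C7, leaves behind when it adds to a C3 aldehyde.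
4. Forward order: the E alkene C6=C1' is made first on a butynediol-derived vinyl iodide, then the dienyl ether, the C3–C5 arm, the allylboronate and the aldehyde follow. The only ring (the oxepane) closes in the allylboration, and the side chain is then grown from the vinyl group, with the enone last.
5. Stereochemistry: C2/C3 relative from the E enol ether in a chair transition state, absolute from a chiral phosphoric acid; C4'' from the (R)-Roche ester; C6=C1' from trans-hydrostannation and stereoretentive coupling; C6''=C7'' from syn-hydrozirconation.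

Key step: step 10

Assumption: the facial preference of the phosphoric acid is carried over from intermolecular aldehyde allylborations (R acid, Re face), so the S acid is specified for Si-face attack at C3; the sense would be checked on 15 (Mosher ester analysis) and the R acid used if it is reversed.

**Route**

Step 1
Reactants: 1 but-2-yne-1,4-diol
Product: 2 4-(tert-butyldimethylsilyloxy)but-2-yn-1-ol
Conditions: NaH (1.0 equiv), THF, 0 °C to rt; then TBSCl (1.0 equiv)
Reagents that add atoms: tert-butyldimethylsilyl chloride, C[Si](C)(Cl)C(C)(C)C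
Why: Monosilylation of a symmetrical diol through its sparingly soluble monosodium alkoxide (Williamson-type O-silylation) should stop at the mono-ether because the alkoxide that has reacted is not regenerated.

Step 2
Reactants: 2 4-(tert-butyldimethylsilyloxy)but-2-yn-1-ol
Product: 3 (2Z)-4-(tert-butyldimethylsilyloxy)-2-(tributylstannyl)but-2-en-1-ol
Conditions: Bu3SnH (1.1 equiv), [Cp*RuCl]4 (1.5 mol%), CH2Cl2, rt
Reagents that add atoms: tributyltin hydride, CCCC[SnH](CCCC)CCCC
Why: Hydroxyl-directed ruthenium-catalysed trans-hydrostannation of a propargylic alcohol should place tin on the alkyne carbon next to the free carbinol (C6) and hydrogen anti on C1', which fixes C7 and C2' trans across the future exocyclic alkene.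

Step 3
Reactants: 3 (2Z)-4-(tert-butyldimethylsilyloxy)-2-(tributylstannyl)but-2-en-1-ol
Product: 4 (2Z)-4-(tert-butyldimethylsilyloxy)-2-iodobut-2-en-1-ol
Conditions: I2 (1.05 equiv), CH2Cl2, 0 °C
Reagents that add atoms: iodine, II
Why: Iododestannylation (electrophilic ipso substitution at the alkenyl C–Sn bond) proceeds with retention of alkene geometry and leaves the C7 hydroxyl free.

Step 4
Reactants: 4 (2Z)-4-(tert-butyldimethylsilyloxy)-2-iodobut-2-en-1-ol; 5 acryloyl chloride
Product: 6 (2Z)-4-(tert-butyldimethylsilyloxy)-2-iodobut-2-en-1-yl prop-2-enoate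
Conditions: Et3N, CH2Cl2, −78 to 0 °C
Reagents that add atoms: none
Why: O-Acylation of a primary allylic alcohol with an acid chloride and an amine base brings in the carbons that become C2, C1'' and C2''.

Step 5
Reactants: 6 (2Z)-4-(tert-butyldimethylsilyloxy)-2-iodobut-2-en-1-yl prop-2-enoate
Product: 7 tert-butyl{[(2Z)-4-(buta-1,3-dien-2-yloxy)-3-iodobut-2-en-1-yl]oxy}dimethylsilane
Conditions: Cp2Ti(μ-Cl)(μ-CH2)AlMe2 (1.3 equiv), pyridine (cat.), THF/toluene, −40 to 0 °C; aq. NaOH; basic alumina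
Reagents that add atoms: Tebbe reagent Cp2Ti(μ-Cl)(μ-CH2)AlMe2, C[Al-]1(C)C[Ti](C2C=CC=C2)(C2C=CC=C2)[Cl+]1
Why: Tebbe methylenation (titanium methylidene olefination of an ester carbonyl) turns the acrylate into the 2-alkoxy-1,3-diene at or below 0 °C, which avoids Claisen rearrangement of the allyl vinyl ether and spares the vinyl iodide and silyl ether; the new CH2 becomes the C2 methyl group.

Step 6
Reactants: 7 tert-butyl{[(2Z)-4-(buta-1,3-dien-2-yloxy)-3-iodobut-2-en-1-yl]oxy}dimethylsilane; 8 allyl acetate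
Product: 10 (4E)-4-[(buta-1,3-dien-2-yloxy)methyl]-6-(tert-butyldimethylsilyloxy)hex-4-en-1-yl acetate, via 3-acetoxypropyl-9-BBN 9 (not isolated)
Conditions: 8 (1.6 equiv), 9-BBN (1.5 equiv), THF, 0 °C to rt; then 3 M aq. K3PO4, 7, Pd(dppf)Cl2 (5 mol%), AsPh3, DMF, rt
Reagents that add atoms: none
Why: B-alkyl Suzuki–Miyaura coupling: 9-BBN hydroborates allyl acetate at the terminus and the alkylborane couples with the vinyl iodide with retention, so the C3–C5 arm ends up cis to C2' (E alkene), and at room temperature transmetalation of the borate should outpace carbopalladation of the pendant diene.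

Step 7
Reactants: 10 (4E)-4-[(buta-1,3-dien-2-yloxy)methyl]-6-(tert-butyldimethylsilyloxy)hex-4-en-1-yl acetate
Product: 11 (4E)-6-(tert-butyldimethylsilyloxy)-4-({[(2E)-4-(4,4,5,5-tetramethyl-1,3,2-dioxaborolan-2-yl)but-2-en-2-yl]oxy}methyl)hex-4-en-1-yl acetate
Conditions: pinacolborane (1.05 equiv), Ni(cod)2 (2.5 mol%), PCy3 (2.5 mol%), toluene, rt
Reagents that add atoms: pinacolborane, [H]B1OC(C)(C)C(C)(C)O1
Why: Proposed new method: zerovalent nickel with PCy3 should bind the s-cis diene, pass hydride from pinacolborane to the CH2 terminus on the alkoxy-bearing carbon and boron to the unhindered far terminus through an η3-allyl nickel boryl, which leaves the former termini cis on the new C2=C1'' bond (methyl cis and O1 trans to CH2B, the E enol ether); the closest known reaction type is the nickel-catalysed 1,4-hydroboration of 2-alkyl-1,3-dienes to stereodefined trisubstituted allylboronates.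

Step 8
Reactants: 11 (4E)-6-(tert-butyldimethylsilyloxy)-4-({[(2E)-4-(4,4,5,5-tetramethyl-1,3,2-dioxaborolan-2-yl)but-2-en-2-yl]oxy}methyl)hex-4-en-1-yl acetate
Product: 12 (4E)-6-(tert-butyldimethylsilyloxy)-4-({[(2E)-4-(4,4,5,5-tetramethyl-1,3,2-dioxaborolan-2-yl)but-2-en-2-yl]oxy}methyl)hex-4-en-1-ol
Conditions: K2CO3 (0.2 equiv), MeOH, 0 °C; pH 7 buffer work-up
Reagents that add atoms: none
Why: Base-catalysed transesterification (Zemplén-type methanolysis) removes the acetate under conditions that neither hydrolyse the enol ether nor cleave the pinacol boronate.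

Step 9
Reactants: 12 (4E)-6-(tert-butyldimethylsilyloxy)-4-({[(2E)-4-(4,4,5,5-tetramethyl-1,3,2-dioxaborolan-2-yl)but-2-en-2-yl]oxy}methyl)hex-4-en-1-ol
Product: 13 (4E)-6-(tert-butyldimethylsilyloxy)-4-({[(2E)-4-(4,4,5,5-tetramethyl-1,3,2-dioxaborolan-2-yl)but-2-en-2-yl]oxy}methyl)hex-4-enal
Conditions: Dess–Martin periodinane (1.3 equiv), pyridine (5 equiv), CH2Cl2, 0 °C; cold work-up, used at once
Reagents that add atoms: none
Why: Dess–Martin oxidation buffered with pyridine gives the aldehyde under non-acidic, non-aqueous conditions tolerated by pinacol boronates and enol ethers, and the product is carried on cold to limit uncatalysed ring closure.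

Step 10
Reactants: 13 (4E)-6-(tert-butyldimethylsilyloxy)-4-({[(2E)-4-(4,4,5,5-tetramethyl-1,3,2-dioxaborolan-2-yl)but-2-en-2-yl]oxy}methyl)hex-4-enal
Product: 15 (2S,3R,6E)-6-[2-(tert-butyldimethylsilyloxy)ethylidene]-2-methyl-2-vinyloxepan-3-ol, via O-pinacolboryl ether 14 (not isolated)
Conditions: (S)-3,3'-bis(2,4,6-triisopropylphenyl)-1,1'-binaphthyl-2,2'-diyl hydrogen phosphate (5 mol%), 4 Å molecular sieves, toluene, −30 °C; then aq. NaHCO3
Reagents that add atoms: none
Why: Proposed new method: the phosphoric acid hydrogen-bonds to a pinacol oxygen and so raises the Lewis acidity of boron, the C3 aldehyde oxygen binds boron, and the γ-carbon C2 adds to C3 through a six-membered chair while the O1–C7–C6–C5–C4 tether closes the oxepane; the closest known reaction types are the chiral phosphoric acid-catalysed intermolecular allylboration of aldehydes with pinacol allylboronates and the thermal intramolecular addition of tethered γ-alkoxyallyl boronates to aldehydes. The ring closes by C2–C3 bond formation in a 7-exo-trig mode with respect to the aldehyde. In the chair the E enol ether puts O1 equatorial and the methyl group axial on C2, and the tether holds C4 equatorial on C3, so the C3 hydroxyl should come out cis to the methyl and trans to the vinyl group: both centres are set as a pair by the alkene geometry. The absolute sense (Si face of the aldehyde, 2S,3R) is set by the S acid. The step needs γ-selectivity, which the cyclic transition state enforces, and a slow uncatalysed background, which the γ,γ-disubstituted pinacol ester, the low temperature and the seven-membered ring size should provide. Aqueous work-up cleaves the O–B bond of 14.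

Step 11
Reactants: 15 (2S,3R,6E)-6-[2-(tert-butyldimethylsilyloxy)ethylidene]-2-methyl-2-vinyloxepan-3-ol
Product: 16 (2S,3R,6E)-6-[2-(tert-butyldimethylsilyloxy)ethylidene]-2-methyl-3-(triethylsilyloxy)-2-vinyloxepane
Conditions: TESOTf, 2,6-lutidine, CH2Cl2, −78 to 0 °C
Reagents that add atoms: triethylsilyl trifluoromethanesulfonate, CC[Si](CC)(CC)OS(=O)(=O)C(F)(F)F
Why: Silylation of the hindered secondary alcohol with a silyl triflate and 2,6-lutidine masks O3 for the organometallic steps and is removed with the other silyl groups at the end.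

Step 12
Reactants: 16 (2S,3R,6E)-6-[2-(tert-butyldimethylsilyloxy)ethylidene]-2-methyl-3-(triethylsilyloxy)-2-vinyloxepane
Product: 18 2-[(2S,3R,6E)-6-[2-(tert-butyldimethylsilyloxy)ethylidene]-2-methyl-3-(triethylsilyloxy)oxepan-2-yl]ethanol, via B-alkyl-9-BBN 17 (not isolated)
Conditions: 9-BBN, THF, 0 °C to rt; then aq. NaOH, H2O2, 0 °C
Reagents that add atoms: hydrogen peroxide, OO
Why: Hydroboration–oxidation with 9-BBN is anti-Markovnikov and selective for the monosubstituted vinyl group over the trisubstituted exocyclic alkene, giving the C2'' alcohol without touching C2 or C3.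

Step 13
Reactants: 18 2-[(2S,3R,6E)-6-[2-(tert-butyldimethylsilyloxy)ethylidene]-2-methyl-3-(triethylsilyloxy)oxepan-2-yl]ethanol
Product: 19 (2S,3R,6E)-6-[2-(tert-butyldimethylsilyloxy)ethylidene]-2-(2-iodoethyl)-2-methyl-3-(triethylsilyloxy)oxepane
Conditions: I2, PPh3, imidazole, CH2Cl2, 0 °C to rt
Reagents that add atoms: iodine, II
Why: Garegg–Samuelsson (Appel-type) iodination converts the primary alcohol into the primary iodide under near-neutral conditions compatible with both silyl ethers.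

Step 14
Reactants: 20 methyl (2R)-3-hydroxy-2-methylpropanoate
Product: 21 methyl (2S)-3-iodo-2-methylpropanoate
Conditions: I2, PPh3, imidazole, CH2Cl2, 0 °C to rt
Reagents that add atoms: iodine, II
Why: The same Appel-type iodination does not touch the α-stereocentre (the descriptor becomes S only because iodine outranks the ester).

Step 15
Reactants: 19 (2S,3R,6E)-6-[2-(tert-butyldimethylsilyloxy)ethylidene]-2-(2-iodoethyl)-2-methyl-3-(triethylsilyloxy)oxepane; 21 methyl (2S)-3-iodo-2-methylpropanoate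
Product: 23 methyl (2R)-5-[(2S,3R,6E)-6-[2-(tert-butyldimethylsilyloxy)ethylidene]-2-methyl-3-(triethylsilyloxy)oxepan-2-yl]-2-methylpentanoate, via alkylzinc iodide 22 (not isolated)
Conditions: 21, Zn dust (I2-activated), THF/NMP, 40 °C; then 19, Pd2(dba)3 (2 mol%), PCyp3 (8 mol%), N-methylimidazole (1.2 equiv), THF/NMP 2:1, 80 °C
Reagents that add atoms: none
Why: Alkyl–alkyl Negishi coupling: zinc insertion gives a configurationally stable β-ester alkylzinc iodide, and the bulky electron-rich trialkylphosphine on palladium allows oxidative addition of the unactivated primary iodide and coupling ahead of β-hydride elimination, joining C2''–C3'' and bringing in C4'' with the R configuration of the chiral pool.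

Step 16
Reactants: 23 methyl (2R)-5-[(2S,3R,6E)-6-[2-(tert-butyldimethylsilyloxy)ethylidene]-2-methyl-3-(triethylsilyloxy)oxepan-2-yl]-2-methylpentanoate
Product: 24 (2R)-5-[(2S,3R,6E)-6-[2-(tert-butyldimethylsilyloxy)ethylidene]-2-methyl-3-(triethylsilyloxy)oxepan-2-yl]-N-methoxy-N,2-dimethylpentanamide
Conditions: MeNH(OMe)·HCl (3 equiv), iPrMgCl (6 equiv), THF, −20 to 0 °C
Reagents that add atoms: N,O-dimethylhydroxylamine hydrochloride, Cl.CNOC
Why: Weinreb amide formation by aminolysis of the ester with the chloromagnesium amide is fast at low temperature and is a standard way to convert α-methyl esters without epimerisation.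

Step 17
Reactants: 25 2-methylbut-3-yn-2-ol
Product: 26 triethyl[(2-methylbut-3-yn-2-yl)oxy]silane
Conditions: TESOTf, 2,6-lutidine, CH2Cl2, 0 °C
Reagents that add atoms: triethylsilyl trifluoromethanesulfonate, CC[Si](CC)(CC)OS(=O)(=O)C(F)(F)F
Why: Silylation of the tertiary propargylic alcohol with a silyl triflate protects the future C8'' hydroxyl from the organometallic reagents.

Step 18
Reactants: 26 triethyl[(2-methylbut-3-yn-2-yl)oxy]silane
Product: 28 triethyl{[(3E)-4-iodo-2-methylbut-3-en-2-yl]oxy}silane, via alkenylzirconocene chloride 27 (not isolated)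
Conditions: Cp2Zr(H)Cl, THF, rt; then I2, 0 °C
Reagents that add atoms: iodine, II
Why: Hydrozirconation of the terminal alkyne is a syn addition with zirconium at the terminus, and iodinolysis with retention gives the E vinyl iodide that defines the C6''=C7'' geometry.

Step 19
Reactants: 24 (2R)-5-[(2S,3R,6E)-6-[2-(tert-butyldimethylsilyloxy)ethylidene]-2-methyl-3-(triethylsilyloxy)oxepan-2-yl]-N-methoxy-N,2-dimethylpentanamide; 28 triethyl{[(3E)-4-iodo-2-methylbut-3-en-2-yl]oxy}silane
Product: 31 (3E,6R)-9-[(2S,3R,6E)-6-[2-(tert-butyldimethylsilyloxy)ethylidene]-2-methyl-3-(triethylsilyloxy)oxepan-2-yl]-2,6-dimethyl-2-(triethylsilyloxy)non-3-en-5-one, via alkenyllithium 29 (not isolated), via lithium hemiaminal alkoxide 30 (not isolated)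
Conditions: 28, tBuLi (2.0 equiv), Et2O, −78 °C; then 24, −78 to −40 °C; then AcOH, −78 °C to rt
Reagents that add atoms: none
Why: Weinreb ketone synthesis: iodine–lithium exchange with retention gives the E alkenyllithium, which adds once to the amide to form a chelated tetrahedral adduct that collapses to the enone only on acidic quench, so neither over-addition nor, at −78 °C, epimerisation at C4'' is expected.

Step 20
Reactants: 31 (3E,6R)-9-[(2S,3R,6E)-6-[2-(tert-butyldimethylsilyloxy)ethylidene]-2-methyl-3-(triethylsilyloxy)oxepan-2-yl]-2,6-dimethyl-2-(triethylsilyloxy)non-3-en-5-one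
Product: 32 (3E,6R)-2-hydroxy-9-[(2S,3R,6E)-3-hydroxy-6-(2-hydroxyethylidene)-2-methyloxepan-2-yl]-2,6-dimethylnon-3-en-5-one
Conditions: HF·pyridine, pyridine, THF, 0 °C to rt
Reagents that add atoms: none
Why: Global desilylation with buffered HF·pyridine removes the primary TBS and the secondary and tertiary TES groups under mildly acidic conditions that avoid base-mediated epimerisation of C4'' or conjugate addition to the enone.

**Compound list**

1 | but-2-yne-1,4-diol | OCC#CCO | starting material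
2 | 4-(tert-butyldimethylsilyloxy)but-2-yn-1-ol | OCC#CCO[Si](C)(C)C(C)(C)C | intermediate
3 | (2Z)-4-(tert-butyldimethylsilyloxy)-2-(tributylstannyl)but-2-en-1-ol | OC/C(=C/CO[Si](C)(C)C(C)(C)C)[Sn](CCCC)(CCCC)CCCC | intermediate
4 | (2Z)-4-(tert-butyldimethylsilyloxy)-2-iodobut-2-en-1-ol | OC/C(I)=C/CO[Si](C)(C)C(C)(C)C | intermediate
5 | acryloyl chloride | C=CC(=O)Cl | starting material
6 | (2Z)-4-(tert-butyldimethylsilyloxy)-2-iodobut-2-en-1-yl prop-2-enoate | C=CC(=O)OC/C(I)=C/CO[Si](C)(C)C(C)(C)C | intermediate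
7 | tert-butyl{[(2Z)-4-(buta-1,3-dien-2-yloxy)-3-iodobut-2-en-1-yl]oxy}dimethylsilane | C=CC(=C)OC/C(I)=C/CO[Si](C)(C)C(C)(C)C | intermediate
8 | allyl acetate | C=CCOC(C)=O | starting material
9 | 3-(9-borabicyclo[3.3.1]nonan-9-yl)propyl acetate (not isolated) | CC(=O)OCCCB1C2CCCC1CCC2 | intermediate
10 | (4E)-4-[(buta-1,3-dien-2-yloxy)methyl]-6-(tert-butyldimethylsilyloxy)hex-4-en-1-yl acetate | C=CC(=C)OC/C(=C/CO[Si](C)(C)C(C)(C)C)CCCOC(C)=O | intermediate
11 | (4E)-6-(tert-butyldimethylsilyloxy)-4-({[(2E)-4-(4,4,5,5-tetramethyl-1,3,2-dioxaborolan-2-yl)but-2-en-2-yl]oxy}methyl)hex-4-en-1-yl acetate | CC(=O)OCCC/C(=C\CO[Si](C)(C)C(C)(C)C)CO/C(C)=C/CB1OC(C)(C)C(C)(C)O1 | intermediate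
12 | (4E)-6-(tert-butyldimethylsilyloxy)-4-({[(2E)-4-(4,4,5,5-tetramethyl-1,3,2-dioxaborolan-2-yl)but-2-en-2-yl]oxy}methyl)hex-4-en-1-ol | OCCC/C(=C\CO[Si](C)(C)C(C)(C)C)CO/C(C)=C/CB1OC(C)(C)C(C)(C)O1 | intermediate
13 | (4E)-6-(tert-butyldimethylsilyloxy)-4-({[(2E)-4-(4,4,5,5-tetramethyl-1,3,2-dioxaborolan-2-yl)but-2-en-2-yl]oxy}methyl)hex-4-enal (key-step precursor) | O=CCC/C(=C\CO[Si](C)(C)C(C)(C)C)CO/C(C)=C/CB1OC(C)(C)C(C)(C)O1 | intermediate
14 | 2-{[(2S,3R,6E)-6-[2-(tert-butyldimethylsilyloxy)ethylidene]-2-methyl-2-vinyloxepan-3-yl]oxy}-4,4,5,5-tetramethyl-1,3,2-dioxaborolane (not isolated) | C=C[C@]1(C)OC/C(=C/CO[Si](C)(C)C(C)(C)C)CC[C@H]1OB1OC(C)(C)C(C)(C)O1 | intermediate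
15 | (2S,3R,6E)-6-[2-(tert-butyldimethylsilyloxy)ethylidene]-2-methyl-2-vinyloxepan-3-ol (key-step product) | C=C[C@]1(C)OC/C(=C/CO[Si](C)(C)C(C)(C)C)CC[C@H]1O | intermediate
16 | (2S,3R,6E)-6-[2-(tert-butyldimethylsilyloxy)ethylidene]-2-methyl-3-(triethylsilyloxy)-2-vinyloxepane | C=C[C@]1(C)OC/C(=C/CO[Si](C)(C)C(C)(C)C)CC[C@H]1O[Si](CC)(CC)CC | intermediate
17 | 9-{2-[(2S,3R,6E)-6-[2-(tert-butyldimethylsilyloxy)ethylidene]-2-methyl-3-(triethylsilyloxy)oxepan-2-yl]ethyl}-9-borabicyclo[3.3.1]nonane (not isolated) | C1CCC2CCCC1B2CC[C@]1(C)OC/C(=C/CO[Si](C)(C)C(C)(C)C)CC[C@H]1O[Si](CC)(CC)CC | intermediate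
18 | 2-[(2S,3R,6E)-6-[2-(tert-butyldimethylsilyloxy)ethylidene]-2-methyl-3-(triethylsilyloxy)oxepan-2-yl]ethanol | OCC[C@]1(C)OC/C(=C/CO[Si](C)(C)C(C)(C)C)CC[C@H]1O[Si](CC)(CC)CC | intermediate
19 | (2S,3R,6E)-6-[2-(tert-butyldimethylsilyloxy)ethylidene]-2-(2-iodoethyl)-2-methyl-3-(triethylsilyloxy)oxepane | ICC[C@]1(C)OC/C(=C/CO[Si](C)(C)C(C)(C)C)CC[C@H]1O[Si](CC)(CC)CC | intermediate
20 | methyl (2R)-3-hydroxy-2-methylpropanoate | C[C@H](CO)C(=O)OC | starting material
21 | methyl (2S)-3-iodo-2-methylpropanoate | C[C@H](CI)C(=O)OC | intermediate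
22 | [(2S)-3-methoxy-2-methyl-3-oxopropyl]zinc iodide (not isolated) | C[C@H](C[Zn]I)C(=O)OC | intermediate
23 | methyl (2R)-5-[(2S,3R,6E)-6-[2-(tert-butyldimethylsilyloxy)ethylidene]-2-methyl-3-(triethylsilyloxy)oxepan-2-yl]-2-methylpentanoate | C[C@H](CCC[C@]1(C)OC/C(=C/CO[Si](C)(C)C(C)(C)C)CC[C@H]1O[Si](CC)(CC)CC)C(=O)OC | intermediate
24 | (2R)-5-[(2S,3R,6E)-6-[2-(tert-butyldimethylsilyloxy)ethylidene]-2-methyl-3-(triethylsilyloxy)oxepan-2-yl]-N-methoxy-N,2-dimethylpentanamide | C[C@H](CCC[C@]1(C)OC/C(=C/CO[Si](C)(C)C(C)(C)C)CC[C@H]1O[Si](CC)(CC)CC)C(=O)N(C)OC | intermediate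
25 | 2-methylbut-3-yn-2-ol | CC(C)(O)C#C | starting material
26 | triethyl[(2-methylbut-3-yn-2-yl)oxy]silane | CC[Si](CC)(CC)OC(C)(C)C#C | intermediate
27 | chlorobis(cyclopentadienyl)[(1E)-3-methyl-3-(triethylsilyloxy)but-1-en-1-yl]zirconium (not isolated) | CC[Si](CC)(CC)OC(C)(C)/C=C/[Zr](Cl)(C1C=CC=C1)C1C=CC=C1 | intermediate
28 | triethyl{[(3E)-4-iodo-2-methylbut-3-en-2-yl]oxy}silane | CC[Si](CC)(CC)OC(C)(C)/C=C/I | intermediate
29 | [(1E)-3-methyl-3-(triethylsilyloxy)but-1-en-1-yl]lithium (not isolated) | CC[Si](CC)(CC)OC(C)(C)/C=C/[Li] | intermediate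
30 | lithium alkoxide of the N-methoxy-N-methyl hemiaminal formed from 24 and 29 (aminal carbon configuration undefined; not isolated) | C[C@H](CCC[C@]1(C)OC/C(=C/CO[Si](C)(C)C(C)(C)C)CC[C@H]1O[Si](CC)(CC)CC)C(O[Li])(/C=C/C(C)(C)O[Si](CC)(CC)CC)N(C)OC | intermediate
31 | (3E,6R)-9-[(2S,3R,6E)-6-[2-(tert-butyldimethylsilyloxy)ethylidene]-2-methyl-3-(triethylsilyloxy)oxepan-2-yl]-2,6-dimethyl-2-(triethylsilyloxy)non-3-en-5-one | C[C@H](CCC[C@]1(C)OC/C(=C/CO[Si](C)(C)C(C)(C)C)CC[C@H]1O[Si](CC)(CC)CC)C(=O)/C=C/C(C)(C)O[Si](CC)(CC)CC | intermediate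
32 | (3E,6R)-2-hydroxy-9-[(2S,3R,6E)-3-hydroxy-6-(2-hydroxyethylidene)-2-methyloxepan-2-yl]-2,6-dimethylnon-3-en-5-one | C[C@H](CCC[C@]1(C)OC/C(=C/CO)CC[C@H]1O)C(=O)/C=C/C(C)(C)O | target

**Step count**

Total: 20 steps. Longest linear sequence: 17 steps (1–13, 15, 16, 19, 20).

**Steps most likely to fail**

1. Step 10 (key step). What may go wrong: reversible protonation of the electron-rich enol ether by the phosphoric acid (E/Z scrambling, or migration of the double bond out of the allyl system), and ring closure of the aldehyde–boronate without catalyst in the background; the latter erodes enantiomeric purity.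
Fallback (known chemistry; sets out from 13, returns at 15): the ring is closed without any acid (toluene, 4 Å sieves, 20–40 °C). This is the thermal intramolecular allylboration known for tethered γ-alkoxyallyl boronates, which through the same closed chair should give the racemate with the same relative configuration. It forms 14 and the enantiomeric borate F1, hydrolysed on work-up to 15 and the enantiomeric oxepanol F2. The mixture is esterified with (S)-2-methoxy-2-phenylacetic acid (DCC, DMAP, CH2Cl2) to the O-methylmandelate of 15 F3 and the diastereomeric O-methylmandelate F4. These are separated by chromatography, and methanolysis of F3 (K2CO3, MeOH) returns 15 as a single enantiomer.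

2. Step 7. What may go wrong: delivery of boron to the diene terminus next to the alkoxy carbon followed by β-alkoxy elimination, loss of the cis delivery that defines the E enol ether, or insertion of zerovalent nickel into the allylic C7–O bond.
Fallback (known chemistry; sets out from 10, returns at 15, bypassing steps 7–10): the dienyl ether is kept as a latent C7 hydroxyl and the oxepane is closed by epoxide opening.
   - Methanolysis of the acetate (K2CO3, MeOH) gives the primary alcohol F5; Dess–Martin oxidation (pyridine buffer) gives the aldehyde F6.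
   - Wittig olefination with Ph3P=C(CH3)CO2Et gives the E-enoate F7, and iBu2AlH (CH2Cl2, −78 °C) gives the E-allylic alcohol F8.
   - Sharpless asymmetric epoxidation (Ti(OiPr)4, D-(−)-diethyl tartrate, tBuOOH, 4 Å sieves, CH2Cl2, −20 °C) gives the (2R,3R)-epoxy alcohol F9. This fixes C3 directly and sets C2 in the configuration that opening with inversion converts into 2S.
   - Parikh–Doering oxidation gives the epoxy aldehyde F10, and Wittig methylenation (Ph3P=CH2) the vinyl epoxide F11.
   - Brief PPTS in wet THF at 0 °C hydrolyses the 2-alkoxydiene to the hydroxy vinyl epoxide F12.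
   - Camphorsulfonic acid (cat., CH2Cl2, −40 to 0 °C) closes the ring by 7-endo opening at the tertiary allylic carbon C2 with inversion, giving 15.

3. Step 15. What may go wrong: slow transmetalation of the chelated β-ester alkylzinc, so that β-hydride elimination or protodehalogenation of 19 takes over.
Fallback (sets out from 16, returns at 24): 16 is hydroborated with 9-BBN to 17 as in step 12. Instead of being oxidised, 17 is coupled with methyl (2E)-3-iodo-2-methylprop-2-enoate (B-alkyl Suzuki–Miyaura, Pd(dppf)Cl2, AsPh3, aq. K3PO4, DMF/THF, rt) to give the E-enoate F13. LiOH (THF/MeOH/H2O) gives the enoic acid F14. Carboxylate-directed asymmetric hydrogenation with Ru(OAc)2[(R)-BINAP] (H2, MeOH), the ligand enantiomer being chosen by analogy with tiglic acid, sets C4'' and gives the (R)-acid F15 without touching the undirected exocyclic alkene. Amide coupling with MeNH(OMe)·HCl (EDC·HCl, iPr2NEt, CH2Cl2) gives 24.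

Further compounds
F1 | step 10 | 2-{[(2R,3S,6E)-6-[2-(tert-butyldimethylsilyloxy)ethylidene]-2-methyl-2-vinyloxepan-3-yl]oxy}-4,4,5,5-tetramethyl-1,3,2-dioxaborolane | C=C[C@@]1(C)OC/C(=C/CO[Si](C)(C)C(C)(C)C)CC[C@@H]1OB1OC(C)(C)C(C)(C)O1
F2 | step 10 | (2R,3S,6E)-6-[2-(tert-butyldimethylsilyloxy)ethylidene]-2-methyl-2-vinyloxepan-3-ol | C=C[C@@]1(C)OC/C(=C/CO[Si](C)(C)C(C)(C)C)CC[C@@H]1O
F3 | step 10 | (2S,3R,6E)-6-[2-(tert-butyldimethylsilyloxy)ethylidene]-2-methyl-2-vinyloxepan-3-yl (2S)-2-methoxy-2-phenylacetate | C=C[C@]1(C)OC/C(=C/CO[Si](C)(C)C(C)(C)C)CC[C@H]1OC(=O)[C@@H](OC)c1ccccc1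
F4 | step 10 | (2R,3S,6E)-6-[2-(tert-butyldimethylsilyloxy)ethylidene]-2-methyl-2-vinyloxepan-3-yl (2S)-2-methoxy-2-phenylacetate | C=C[C@@]1(C)OC/C(=C/CO[Si](C)(C)C(C)(C)C)CC[C@@H]1OC(=O)[C@@H](OC)c1ccccc1
F5 | step 7 | (4E)-4-[(buta-1,3-dien-2-yloxy)methyl]-6-(tert-butyldimethylsilyloxy)hex-4-en-1-ol | C=CC(=C)OC/C(=C/CO[Si](C)(C)C(C)(C)C)CCCO
F6 | step 7 | (4E)-4-[(buta-1,3-dien-2-yloxy)methyl]-6-(tert-butyldimethylsilyloxy)hex-4-enal | C=CC(=C)OC/C(=C/CO[Si](C)(C)C(C)(C)C)CCC=O
F7 | step 7 | ethyl (2E,6E)-6-[(buta-1,3-dien-2-yloxy)methyl]-8-(tert-butyldimethylsilyloxy)-2-methylocta-2,6-dienoate | C=CC(=C)OC/C(=C/CO[Si](C)(C)C(C)(C)C)CC/C=C(\C)C(=O)OCC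
F8 | step 7 | (2E,6E)-6-[(buta-1,3-dien-2-yloxy)methyl]-8-(tert-butyldimethylsilyloxy)-2-methylocta-2,6-dien-1-ol | C=CC(=C)OC/C(=C/CO[Si](C)(C)C(C)(C)C)CC/C=C(\C)CO
F9 | step 7 | [(2R,3R)-3-{(3E)-3-[(buta-1,3-dien-2-yloxy)methyl]-5-(tert-butyldimethylsilyloxy)pent-3-en-1-yl}-2-methyloxiran-2-yl]methanol | C=CC(=C)OC/C(=C/CO[Si](C)(C)C(C)(C)C)CC[C@H]1O[C@]1(C)CO
F10 | step 7 | (2S,3R)-3-{(3E)-3-[(buta-1,3-dien-2-yloxy)methyl]-5-(tert-butyldimethylsilyloxy)pent-3-en-1-yl}-2-methyloxirane-2-carbaldehyde | C=CC(=C)OC/C(=C/CO[Si](C)(C)C(C)(C)C)CC[C@H]1O[C@]1(C)C=O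
F11 | step 7 | (2R,3R)-3-{(3E)-3-[(buta-1,3-dien-2-yloxy)methyl]-5-(tert-butyldimethylsilyloxy)pent-3-en-1-yl}-2-methyl-2-vinyloxirane | C=CC(=C)OC/C(=C/CO[Si](C)(C)C(C)(C)C)CC[C@H]1O[C@]1(C)C=C
F12 | step 7 | (2E)-4-(tert-butyldimethylsilyloxy)-2-{2-[(2R,3R)-3-methyl-3-vinyloxiran-2-yl]ethyl}but-2-en-1-ol | OC/C(=C/CO[Si](C)(C)C(C)(C)C)CC[C@H]1O[C@]1(C)C=C
F13 | step 15 | methyl (2E)-5-[(2S,3R,6E)-6-[2-(tert-butyldimethylsilyloxy)ethylidene]-2-methyl-3-(triethylsilyloxy)oxepan-2-yl]-2-methylpent-2-enoate | C/C(=C\CC[C@]1(C)OC/C(=C/CO[Si](C)(C)C(C)(C)C)CC[C@H]1O[Si](CC)(CC)CC)C(=O)OC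
F14 | step 15 | (2E)-5-[(2S,3R,6E)-6-[2-(tert-butyldimethylsilyloxy)ethylidene]-2-methyl-3-(triethylsilyloxy)oxepan-2-yl]-2-methylpent-2-enoic acid | C/C(=C\CC[C@]1(C)OC/C(=C/CO[Si](C)(C)C(C)(C)C)CC[C@H]1O[Si](CC)(CC)CC)C(=O)O
F15 | step 15 | (2R)-5-[(2S,3R,6E)-6-[2-(tert-butyldimethylsilyloxy)ethylidene]-2-methyl-3-(triethylsilyloxy)oxepan-2-yl]-2-methylpentanoic acid | C[C@H](CCC[C@]1(C)OC/C(=C/CO[Si](C)(C)C(C)(C)C)CC[C@H]1O[Si](CC)(CC)CC)C(=O)O
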